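Amounts first: in Friday's run 80.0 mM of starting material and as much partner give 34.02 mM of product at 5.9 h, the last interval adding 1.37 mM, while Saturday's run, with 240 mM of partner, turns nearly all of its starting material.

| flask | starting material | partner | time |
|---|---|---|---|
| Friday's | 80.0 mM | 80.0 mM |  |
| Tuesday's | 32.0 mM | 32.0 mM |  |
| Wednesday's | 120 mM | 80.0 mM |  |
| Saturday's | 80.0 mM | 240 mM |  |
| Sunday's | 26.0 mM | 160 mM | 5.9 h |

- Friday's run (time / h: [product] / mM): 0.45: 10.47; 1.4: 22.17; 2.6: 28.98; 4.1: 32.65; 5.9: 34.02
- Tuesday's run (time / h: [product] / mM): 0.45: 1.18; 1.4: 2.35; 2.6: 3.43; 4.1: 3.88; 5.9: 4.32
- Wednesday's run (time / h: [product] / mM): 0.45: 15.32; 1.4: 32.08; 2.6: 40.53; 4.1: 44.31; 5.9: 45.49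
- Saturday's run (time / h: [product] / mM): 0.45: 51.70; 1.4: 73.18; 2.6: 77.48; 4.1: 78.64; 5.9: 78.92

(readings scatter by 0.2 mM)

- apparent order in [partner] of the starting rate, round the charge of the Friday's run (the rate where two percent of its starting material have turned into product)
- apparent order in [starting material] of the starting rate, round the charge of the Friday's run (the rate where two percent of its starting material have turned into product) (one fixed amount of product, the same in the runs compared)
- product in the Sunday's run at 5.9 h, as a share of the starting material charged

- Overall: starting material + partner -> product.
- Constant volume, constant temperature.
- "The second partner" is partner.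
- An order is taken over about fifteen percent of the charge, up and down.

Two chemists argue over one measure, the exposure of a run: the natural logarithm of starting material charged over starting material remaining. For a step first order in [starting material], this is the time integral of its pseudo-first-order rate constant. At 5.9 h, Friday's exposure reads 0.554 and Saturday's 4.31. Saturday's rests on a remainder of 1.08 mM, read with a scatter of 0.2 mM. The first readings of Wednesday's and Friday's runs give an order in [starting material] of 0.939, taken at fixed time, so exposure can be carried across charges of starting material.

The first chemist holds that activity fades with time whatever the charge, so exposure follows the square of [partner], taken as the charge less half the product made. For Sunday's run, the bare charge gives exposure 2.22, or 89.1 %. Putting that yield back in gives a [partner] of 148 mM against 63.0 mM in Friday's run, hence exposure 3.07, or 95.4 %.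

The second chemist holds that partner itself disappears, and objects that this rule carried to Saturday's run gives 5.61, more than the 4.31 read. She uses instead the exposure order, 1.87: the power joining exposure to the partner charge, read across two runs that bracket Sunday's charge. Sunday's exposure is then 2.02, a yield of 86.7 %. The same comparison at the first readings gives 1.82. I side with her and commit to that order in [partner], 0.939 in [starting material], and 86.7 %.

The forecast, on the first chemist's side, speaks of “activity dying with time” and gives 1.9, 1.05 and 94 %, which differs from the 95.4 % of the round above.

The simulation gives 1.8, 1.1 and 88.0 %, an exposure of 2.12 in Sunday's run.

    starting material + partner → product (1.019 M⁻¹ h⁻¹)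
    starting material + 2 partner → product + partner (42.48 M⁻² h⁻¹)
    partner → lost reagent (0.3445 h⁻¹)
    starting material + partner + product → 2 product (91.80 M⁻² h⁻¹)

With the reaction of partner to lost reagent taken away, Sunday's run gives 99.9 % in place of 88.0 %, so that reaction is the main reason for the shortfall; its exposure would be 7.23 in place of 2.12. The first chemist's view keeps its region, the starting rate round Friday's charge: the reaction of partner to lost reagent is not the reason for the order in [partner] of 1.8 there, which stands at 1.8 without it. Against the 1.87 read from Friday's and Saturday's runs, the exposure order between Friday's reading and Sunday's simulated exposure comes to 1.94.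

All runs are calculated on assumed constants, noise included.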